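The rate constants were drawn at random within sensible limits; the flask was simulated.

I cannot integrate this scheme by hand, so I freeze what hardly moves.

    electrophile + nucleophile → acid set free + target (k1 = 0.0877 M⁻¹ min⁻¹)
    nucleophile + acid set free ⇌ protonated nucleophile, settled at all times (K2 = 5.88 × 10⁵ M⁻¹)
    acid set free + free base ⇌ salt of the base, settled at all times (K3 = 1.4 × 10⁵ M⁻¹)
    target ⇌ isomer of the product (K4 = 0.34, k4 = 1.69 × 10⁻⁴ min⁻¹)
    gas ⇌ free base, rate k5*(csat - [free base]) (k5 = 0.159 min⁻¹, csat = 0.94 mM)

electrophile 10 mM; nucleophile 12.0 mM; gas 0.94 mM (held); time 8.0 h

- at the start none of free base is dissolved
- run time (flask): 8.0 h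

* part of the electrophile that has reacted at 8.0 h
* share of the unused nucleophile that is free and not bound as protonated nucleophile, at 8.0 h

The free base crosses from the gas in about 6.29 min, far shorter than the 8.0 h of the run, so I freeze it at 0.94 mM. The isomerisation of the target touches neither partner of the coupling, so I drop it.

Each coupling sets one acid free, and with the free base at that level and the nucleophile at its charge, the fast balances share it between the two in the ratio 53.6. The nucleophile therefore takes nearly all of the acid. The nucleophile lost per electrophile reacted, one molecule coupled plus the share protonated, is the price of a turnover, 1.98. So at this frozen price the 12.0 mM charged covers 6.06 mM of turnovers, less than the 10 mM of electrophile: at 1.20 equivalents, the nucleophile is still the limiting reagent.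

With a the electrophile charged, b the nucleophile charged, k the coupling constant, n the price and m = b/n the turnovers covered, the second-order law integrates to a reacted part m(E − 1)/(aE − m), where E = exp[(na − b)kt]. Here E is 1.39, which gives 30.1 %.

The weak link is the frozen price: its ratio was taken with the nucleophile at its charge. By the end, free nucleophile stands near 6.04 mM, so the ratio falls to 27.0 and the price to 1.96. With this end price held over the whole run, E is 1.38, the reacted part is 30.2 %, and the free share of the unused nucleophile is 67.6 %. I commit to these.

The forecast gives 30.2 % and 67.5 %, holding that “each turnover uses up about two nucleophile equivalents”.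

The flask gives 30.1 % reacted and 67.7 % of the unused nucleophile free. At 8.00 h it holds 2.91 mM of protonated nucleophile beside 0.107 mM of salt of the base, so its price over the run reads 1.97. The neighbour flask with 17 mM of electrophile has 0.706 equiv of nucleophile. At the price 1.98, reckoned for the charged nucleophile, its 12.0 mM of nucleophile again covers 6.06 mM of turnovers, and the same formula gives 24.9 % of its electrophile reacted. That neighbour flask shows 25.0 %.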